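## The problem

The target is an elemanolide (elemane numbering is used for every compound below): a cyclohexane C5–C10 with five stereocentres, trans-fused at C6/C7 to an α-methylene-γ-butyrolactone (O6–C12(=O)–C11=C13). It carries an 8α-ester of 2-(hydroxymethyl)acrylic acid, a quaternary C10 with a vinyl group (C1=C2, α) and an acetoxymethyl group (C14, β), and a 2-substituted acrolein (C3=C4–C15HO, β) on C5. The four contiguous centres C5–C8 are all-trans and all-equatorial. C6 and C8 are therefore accessible by equilibration next to a carbonyl at C7, and C7 by axial delivery of hydrogen. The real stereochemical problem is the vicinal pair C5 (tertiary)/C10 (quaternary), with C14 cis to C4. The three Michael acceptors (α-methylene lactone, hydroxymethacrylate, enal), the acetate and the free allylic alcohol do not survive amide bases, hydride, soft nucleophiles or hydrogenation, so they must appear at the very end.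

Two features of the structure make the key step possible:

- Without the C5 substituent the ring has a mirror plane through C7 and C10 (C6 and C8 both carry α-oxygen). The ring therefore maps onto a 4,4-disubstituted cyclohexa-2,5-dienone with C7 as the carbonyl, C6/C8 as α-carbons and C5/C9 as β-carbons.
- O14 and the enal methylene C3 are 1,5-related through C14–C10–C5–C4 and lie on the same face. The 14-acyloxy enal is thus the ring-opened (retro-oxa-Michael) form of a cis-fused tetrahydropyran O14–C3–C4–C5–C10–C14. The C14 oxygen can carry acrolein to C5.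

## Retrosynthesis

**Enal and acetate (36 ⇒ 35 ⇒ 33 ⇒ 31).** No skeletal bond is cut. The C3=C4 enal and the C14 acetate are traced back to the closed tetrahydropyran aldehyde 31 by reconnecting O14 to C3. The alternative, carrying a free enal or an acetate through enolate and hydride chemistry, is not viable. An isopropenyl→enal oxidation at the end would compete with three other allylic sites. In 31 one ring masks both the enal and the C14 oxygen. The forward step must break O14–C3 irreversibly although the closed form is the more stable one; transfer of silicon from an enol oxygen to O14 is to supply the driving force (31 → 33).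

**Side-chain ester (31 ⇒ 26 + 29).** The C8–O acyl bond is cut. Late acylation keeps the acrylate away from hydride and enolate steps. The forward reaction has to acylate an equatorial secondary alcohol next to an α-methylene lactone; acid 29 comes in two steps from 27.

**Lactone (26 ⇒ 25 ⇒ 22 ⇒ 21 ⇒ 18 + 19).** Three cuts: C11=C13 (methylenation), C7–H (conjugate hydride) and C7=C11 together with O6–C12 (acylation/intramolecular Wittig with 19). C7 is the former dienone carbonyl, so C11 has to arrive at an sp2 C7. An epoxide opening at C7 would give the diaxial, not the all-equatorial, array. Olefination followed by axial hydride addition puts C11 equatorial. Precursor 18 is a simple α-hydroxy ketone.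

**Ring oxygens (18 ⇒ 15 ⇒ 13).** The C6–O and C8–O bonds are cut. Both carbons are α to the C7 ketone, so two enol ether oxidations suffice and both centres can settle equatorial. Doing C8 first (through the enone) and C6 second gives O8 protected and O6 free without extra protecting-group steps. The cis-fused pyran ring of 13 blocks the β-face.

**Key disconnection (13 ⇒ 9 + 10).** O14–C3 and C4–C5 are cut. This removes the bicyclic framework, both stereocentres C5 and C10, and the masked enal in one operation. The precursor 9 is achiral and has no stereocentre. The forward reaction must choose one of two enantiotopic enone halves and deliver C4 to the face of C14.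

**Dienone (9 ⇒ 8 ⇒ 7 ⇒ 3 + 4; 3 ⇒ 2 ⇒ 1).** The quaternary carbon is made by a Diels–Alder reaction of diene 4 with 2-substituted acrolein 3 (C5–C10 and C8–C9 of the later ring). The formyl group becomes the vinyl group by Wittig methylenation, and dehydrogenation gives the dienone. Aldehyde 3 comes from diol 1 in two steps.

## Roads not taken

**Alternative 1:** (the most obvious). Cut C5–C10 and C8–C9 by a Diels–Alder reaction of a 1-(2-propenyl)butadiene with an α-methylene lactone dienophile, giving spirolactone A1 with the endo carbonyl (C14) cis to the C5 substituent. The C6=C7 alkene would then be epoxidised and opened at C7 by an acetate-type nucleophile; C8 would be oxidised allylically; methylenation and isopropenyl→enal oxidation would come last. The chosen plan is better for four reasons: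
- Absolute control would need an enantioselective cycloaddition for an unusual diene/dienophile pair, or a resolution.
- A1 has no handle at C8.
- In the chair fixed by C10 and C5, trans-diaxial epoxide opening delivers the nucleophile to the wrong carbon or gives a diaxial triad, whereas the target is all-equatorial.
- The late allylic oxidations must discriminate between several allylic positions, and the sequence is clearly longer.

**Alternative 2:** (biomimetic). Cut C5–C10 by a Cope rearrangement of the (E,E)-germacranolide A2 through a chair transition state, which would give the trans-divinyl pattern directly. The plan is rejected because A2 is not simpler than 36. It keeps C6, C7, C8, both esters, the lactone and the enal, and adds two stereodefined trisubstituted ring alkenes in a strained ten-membered ring. The rearrangement is reversible, and conjugation of C4=C5 with the aldehyde stabilises the germacrane side. The key step would come last and simplify nothing before it.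

**Alternative 3:** Cut C6–C7 and O6–C12 by an intramolecular Barbier-type allylation/lactonisation of the open-chain aldehyde A3 (carbocycle and lactone in one step), with C5–C10 made earlier by an ester-enolate Claisen rearrangement. The plan is rejected for these reasons:
- A3 needs C5/C10 and the remote C8 set independently on a flexible chain.
- The allylmetal carries a δ-silyloxy group and can undergo 1,4-elimination.
- The ring closure must select one of four C6/C7 diastereomers.
- The enal oxidation level still has to be raised afterwards.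
- The run-up to A3 is long and linear.

Key step: step 6

Assumption: the (S)-amine of step 6 and the (R)-bisphosphine of step 10 are taken to induce the drawn series; if either induces the opposite sense, its mirror image is used and nothing else changes.
Convention: from 12 on, H5 is α and C14 is β (vinyl α); C4 in 12–32 is an inconsequential epimer mixture (it becomes sp2 in step 16) and is left undefined in the SMILES.

## Steps

Step 1
Reactants: 1 2-methylenepropane-1,3-diol
Product: 2 2-{[(tert-butyldimethylsilyl)oxy]methyl}prop-2-en-1-ol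
Conditions: NaH (1.0 equiv), THF, 0 °C to rt; TBSCl (1.0 equiv)
Reagents that add atoms: tert-butyldimethylsilyl chloride, CC(C)(C)[Si](C)(C)Cl
Why: Monosilylation of a symmetrical diol through its monosodium alkoxide; no stereocentre is involved.

Step 2
Reactants: 2 2-{[(tert-butyldimethylsilyl)oxy]methyl}prop-2-en-1-ol
Product: 3 2-{[(tert-butyldimethylsilyl)oxy]methyl}prop-2-enal
Conditions: MnO2 (excess), CH2Cl2, rt
Reagents that add atoms: none
Why: Manganese dioxide oxidation of an allylic alcohol should stop at the 2-substituted acrolein.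

Step 3
Reactants: 3 2-{[(tert-butyldimethylsilyl)oxy]methyl}prop-2-enal; 4 (E)-1-methoxy-3-(trimethylsilyloxy)buta-1,3-diene
Product: 7 rac-4-{[(tert-butyldimethylsilyl)oxy]methyl}-4-vinylcyclohex-2-en-1-one, via cycloadduct 5 (not isolated), via vinyl cycloadduct 6 (not isolated)
Conditions: toluene, rt to 50 °C; then Ph3P=CH2 (from Ph3PCH3Br, KOtBu), THF, 0 °C; then 1 M HCl, THF, 0 °C
Reagents that add atoms: methyltriphenylphosphonium bromide, C[P+](c1ccccc1)(c1ccccc1)c1ccccc1.[Br-]
Why: The Diels–Alder reaction of the 1,3-dioxygenated diene with the 2-substituted acrolein bonds the methoxy-bearing terminus to the formyl-bearing carbon; Wittig methylenation turns the non-enolisable aldehyde into the vinyl group before the enone exists; acid then gives the 4,4-disubstituted cyclohexenone by enol ether hydrolysis and loss of methanol. The quaternary carbon forms racemic, which does not matter because step 4 makes it non-stereogenic.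

Step 4
Reactants: 7 rac-4-{[(tert-butyldimethylsilyl)oxy]methyl}-4-vinylcyclohex-2-en-1-one
Product: 8 4-{[(tert-butyldimethylsilyl)oxy]methyl}-4-vinylcyclohexa-2,5-dien-1-one
Conditions: IBX (2 equiv), DMSO/fluorobenzene, 70 °C
Reagents that add atoms: none
Why: IBX dehydrogenation of a ketone; only the saturated CH2–CH2 edge can react, giving the cross-conjugated achiral dienone, and the quaternary carbon prevents aromatisation.

Step 5
Reactants: 8 4-{[(tert-butyldimethylsilyl)oxy]methyl}-4-vinylcyclohexa-2,5-dien-1-one
Product: 9 4-(hydroxymethyl)-4-vinylcyclohexa-2,5-dien-1-one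
Conditions: HF·pyridine, THF, 0 °C
Reagents that add atoms: none
Why: Acidic fluoride desilylation; base is avoided because the alkoxide of 9 could lose formaldehyde with aromatisation.

Step 6
Reactants: 9 4-(hydroxymethyl)-4-vinylcyclohexa-2,5-dien-1-one; 10 acrolein
Product: 13 (5αH)-3,14-epoxy-15,15-dimethoxy-11,12,13-trinorelema-1,8-dien-7-one, via alkoxy aldehyde 11 (not isolated), via bicyclic aldehyde 12 (not isolated)
Conditions: (S)-2-[diphenyl(trimethylsilyloxy)methyl]pyrrolidine (20 mol %), PhCO2H (20 mol %), toluene, 0 °C to rt, slow addition of 10; then HC(OMe)3, MeOH, TsOH·H2O, 0 °C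
Reagents that add atoms: trimethyl orthoformate, COC(OC)OC; methanol, CO
Why: Iminium activation of 10 lets the C14 hydroxyl of 9 add to C3 (oxa-Michael), and the enamine of 11 then attacks one of the two enantiotopic enone β-carbons (C5) in a 6-exo-trig Michael addition that closes the tetrahydropyran O14–C3–C4–C5–C10–C14 and breaks the symmetry of the dienone. The closest known reaction types are the amine-catalysed oxa-Michael/Michael desymmetrisation of 4-hydroxycyclohexa-2,5-dienones with enals and the amine-catalysed intramolecular Michael desymmetrisation of 4-(ω-formylalkyl)cyclohexadienones; here the oxygen sits one carbon further out, so a six-membered ether ring forms. The oxa-Michael step is reversible and creates no stereocentre (C3 is CH2), so only the C–C bond formation selects. C5: the three-atom tether C14–O–C3 can reach the planar dienone only from the face that carries C14, so C4 enters cis to C14 and trans to the vinyl group, as in the target. C10: it becomes stereogenic through the choice between C5 and C9, which the shielded face of the catalyst-bound (E)-enamine dictates in a chair-like transition state. C4 is also set but is erased in step 16. The step needs group selection between the two enone halves (catalyst), 1,4- over 1,2-addition (soft enamine) and a single annulation (9 has only one hydroxyl). Aldehyde 12 is acetalised in the same flask because the next steps use hydride, peroxide and amide bases.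

Step 7
Reactants: 13 (5αH)-3,14-epoxy-15,15-dimethoxy-11,12,13-trinorelema-1,8-dien-7-one
Product: 15 (5αH)-3,14-epoxy-15,15-dimethoxy-8α-(triethylsilyloxy)-11,12,13-trinorelem-1-en-7-one, via silyl enol ether 14 (not isolated)
Conditions: Et3SiH, RhCl(PPh3)3 (1 mol %), THF, 50 °C; then dimethyldioxirane, acetone/CH2Cl2, −40 °C to 0 °C
Reagents that add atoms: triethylsilane, CC[SiH](CC)CC; dimethyldioxirane, CC1(C)OO1
Why: Rhodium-catalysed 1,4-hydrosilylation gives the C7=C8 silyl enol ether regiospecifically, and Rubottom oxidation delivers oxygen to C8 from the convex α-face (opposite the pyran ring and the axial C14) with silyl migration to the new oxygen. C8 is α to the ketone, so the equatorial 8α-epimer is also the thermodynamic one.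

Step 8
Reactants: 15 (5αH)-3,14-epoxy-15,15-dimethoxy-8α-(triethylsilyloxy)-11,12,13-trinorelem-1-en-7-one
Product: 18 (5αH)-3,14-epoxy-6α-hydroxy-15,15-dimethoxy-8α-(triethylsilyloxy)-11,12,13-trinorelem-1-en-7-one, via silyl enol ether 16 (not isolated), via bis-silyl ether 17 (not isolated)
Conditions: LiHMDS, TMSCl, THF, −78 °C; then dimethyldioxirane, CH2Cl2, −78 °C to −20 °C; then citric acid, MeOH, 0 °C
Reagents that add atoms: dimethyldioxirane, CC1(C)OO1
Why: Kinetic deprotonation should occur at the C6 methylene and not at the silyloxy-bearing C8; Rubottom oxidation of the C6=C7 enol ether from the α-face (anti to C4 and the pyran ring) gives the 6α-oxygen, again epimerisable and equatorial. Mild acid in methanol removes only the trimethylsilyl group and leaves the acetal intact.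

Step 9
Reactants: 18 (5αH)-3,14-epoxy-6α-hydroxy-15,15-dimethoxy-8α-(triethylsilyloxy)-11,12,13-trinorelem-1-en-7-one; 19 (triphenylphosphoranylidene)ketene
Product: 21 (5αH)-3,14-epoxy-15,15-dimethoxy-8α-(triethylsilyloxy)-13-norelema-1,7(11)-dien-12,6α-olide, via acyl ylide 20 (not isolated)
Conditions: toluene, 100 °C
Reagents that add atoms: none
Why: The 6-hydroxyl adds to the cumulated ylide to give an ester-stabilised phosphorane, which closes onto the neighbouring C7 ketone in an intramolecular Wittig reaction; the lactone is thereby tied to O6 without ambiguity and C11/C12 are installed.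

Step 10
Reactants: 21 (5αH)-3,14-epoxy-15,15-dimethoxy-8α-(triethylsilyloxy)-13-norelema-1,7(11)-dien-12,6α-olide
Product: 22 (5αH,7αH)-3,14-epoxy-15,15-dimethoxy-8α-(triethylsilyloxy)-13-norelem-1-en-12,6α-olide
Conditions: Cu(OAc)2·H2O (5 mol %), (R)-DTBM-SEGPHOS (5.5 mol %), (EtO)2MeSiH, t-BuOH, toluene, 0 °C to rt
Reagents that add atoms: none
Why: Copper hydride 1,4-reduction of a β,β-disubstituted butenolide; hydride should reach C7 along the axial trajectory on the α-face (only H5 and H9 are syn-axial there), which places C11 equatorial and gives the trans-fused lactone, with the chiral bisphosphine chosen to reinforce this face. The vinyl group, acetal and silyl ether are inert to copper hydride.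

Step 11
Reactants: 22 (5αH,7αH)-3,14-epoxy-15,15-dimethoxy-8α-(triethylsilyloxy)-13-norelem-1-en-12,6α-olide
Product: 25 (5αH,7αH)-3,14-epoxy-15,15-dimethoxy-8α-(triethylsilyloxy)elema-1,11(13)-dien-12,6α-olide, via Mannich base 23 (not isolated), via methiodide 24 (not isolated)
Conditions: LDA, THF, −78 °C; CH2=NMe2+ I−, −78 °C to rt; then MeI, MeOH, rt; then aq. NaHCO3
Reagents that add atoms: N,N-dimethylmethyleneiminium iodide, C=[N+](C)C.[I-]
Why: Eschenmoser methylenation: the lactone enolate is aminomethylated at C11, and quaternisation and elimination give the exocyclic methylene; no stereocentre remains at C11 and no other acidic C–H competes.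

Step 12
Reactants: 25 (5αH,7αH)-3,14-epoxy-15,15-dimethoxy-8α-(triethylsilyloxy)elema-1,11(13)-dien-12,6α-olide
Product: 26 (5αH,7αH)-3,14-epoxy-8α-hydroxy-15-oxoelema-1,11(13)-dien-12,6α-olide
Conditions: AcOH/THF/H2O (3:1:1), 35 °C
Reagents that add atoms: water, O
Why: Aqueous acid hydrolyses the dimethyl acetal and the secondary triethylsilyl ether in one operation; the α-methylene lactone tolerates acid, and the aldehyde stays in the closed tetrahydropyran form, which is the stable constitution.

Step 13
Reactants: 27 ethyl 2-(hydroxymethyl)acrylate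
Product: 28 ethyl 2-{[(tert-butyldiphenylsilyl)oxy]methyl}acrylate
Conditions: TBDPSCl, imidazole, CH2Cl2, 0 °C to rt
Reagents that add atoms: tert-butyldiphenylsilyl chloride, CC(C)(C)[Si](Cl)(c1ccccc1)c1ccccc1
Why: Standard silylation of a primary alcohol; the bulky silyl group is chosen to survive steps 15–17.

Step 14
Reactants: 28 ethyl 2-{[(tert-butyldiphenylsilyl)oxy]methyl}acrylate
Product: 29 2-{[(tert-butyldiphenylsilyl)oxy]methyl}acrylic acid
Conditions: LiOH, THF/H2O, 0 °C to rt; then 1 M HCl
Reagents that add atoms: lithium hydroxide, [Li+].[OH-]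
Why: Saponification of an α-substituted acrylate, in which acyl substitution is faster than conjugate addition of hydroxide at the hindered position.

Step 15
Reactants: 26 (5αH,7αH)-3,14-epoxy-8α-hydroxy-15-oxoelema-1,11(13)-dien-12,6α-olide; 29 2-{[(tert-butyldiphenylsilyl)oxy]methyl}acrylic acid
Product: 31 (5αH,7αH)-8α-{2-[(tert-butyldiphenylsilyloxy)methyl]acryloyloxy}-3,14-epoxy-15-oxoelema-1,11(13)-dien-12,6α-olide, via mixed anhydride 30 (not isolated)
Conditions: 29, 2,4,6-trichlorobenzoyl chloride, Et3N, toluene, rt; then 26, DMAP, rt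
Reagents that add atoms: none
Why: Yamaguchi esterification of the equatorial 8α-hydroxyl; the α-branched aldehyde is not acylated and its tetrahydropyran keeps O14 unavailable.

Step 16
Reactants: 31 (5αH,7αH)-8α-{2-[(tert-butyldiphenylsilyloxy)methyl]acryloyloxy}-3,14-epoxy-15-oxoelema-1,11(13)-dien-12,6α-olide
Product: 33 (5αH,7αH)-8α-{2-[(tert-butyldiphenylsilyloxy)methyl]acryloyloxy}-15-oxo-14-(trimethylsilyloxy)elema-1,3,11(13)-trien-12,6α-olide, via silyl enol ether 32 (not isolated)
Conditions: TMSOTf (3 equiv), Et3N (4 equiv), CH2Cl2, −78 °C to 0 °C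
Reagents that add atoms: trimethylsilyl trifluoromethanesulfonate, C[Si](C)(C)OS(=O)(=O)C(F)(F)F
Why: Soft enolisation gives silyl enol ether 32; silylation of the ring oxygen then ionises the allylic C3–O14 bond (vinylogous β-elimination), and loss of the silyl cation from the carbonyl oxygen leaves the enal and the 14-silyl ether. This is the silyl triflate/amine ring opening known for cyclic β-alkoxy carbonyl compounds; the move of silicon from an enol oxygen to an alkyl oxygen supplies the driving force that a bare retro-oxa-Michael lacks. C4 becomes sp2, so the epimers converge.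

Step 17
Reactants: 33 (5αH,7αH)-8α-{2-[(tert-butyldiphenylsilyloxy)methyl]acryloyloxy}-15-oxo-14-(trimethylsilyloxy)elema-1,3,11(13)-trien-12,6α-olide
Product: 35 (5αH,7αH)-14-acetoxy-8α-{2-[(tert-butyldiphenylsilyloxy)methyl]acryloyloxy}-15-oxoelema-1,3,11(13)-trien-12,6α-olide, via hydroxy enal 34 (not isolated)
Conditions: Ac2O, pyridine, DMAP (cat.), THF, 0 °C; then HF·pyridine (1.2 equiv), 0 °C
Reagents that add atoms: acetic anhydride, CC(=O)OC(C)=O
Why: Fluoride cleaves the primary trimethylsilyl ether in the presence of the acylating agent, so alcohol 34 should be acetylated before it can add back to the enal; the tert-butyldiphenylsilyl ether reacts far more slowly under these conditions.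

Step 18
Reactants: 35 (5αH,7αH)-14-acetoxy-8α-{2-[(tert-butyldiphenylsilyloxy)methyl]acryloyloxy}-15-oxoelema-1,3,11(13)-trien-12,6α-olide
Product: 36 (5αH,7αH)-14-acetoxy-8α-[2-(hydroxymethyl)acryloyloxy]-15-oxoelema-1,3,11(13)-trien-12,6α-olide (CNP0185525.1)
Conditions: HF·pyridine (excess), pyridine, THF, 0 °C to rt
Reagents that add atoms: none
Why: Buffered HF·pyridine removes the silyl ether without base and so spares the acetate, both α-methylene carbonyl units and the enal.

## Compound list

1 | 2-methylenepropane-1,3-diol | C=C(CO)CO | starting material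
2 | 2-{[(tert-butyldimethylsilyl)oxy]methyl}prop-2-en-1-ol | C=C(CO)CO[Si](C)(C)C(C)(C)C | intermediate
3 | 2-{[(tert-butyldimethylsilyl)oxy]methyl}prop-2-enal | C=C(C=O)CO[Si](C)(C)C(C)(C)C | intermediate
4 | (E)-1-methoxy-3-(trimethylsilyloxy)buta-1,3-diene | CO/C=C/C(=C)O[Si](C)(C)C | starting material
5 | rac-1-{[(tert-butyldimethylsilyl)oxy]methyl}-2-methoxy-4-(trimethylsilyloxy)cyclohex-3-ene-1-carbaldehyde (diastereomer mixture) | O=CC1(CO[Si](C)(C)C(C)(C)C)CCC(O[Si](C)(C)C)=CC1OC | intermediate
6 | rac-tert-butyl{[2-methoxy-4-(trimethylsilyloxy)-1-vinylcyclohex-3-en-1-yl]methoxy}dimethylsilane (diastereomer mixture) | C=CC1(CO[Si](C)(C)C(C)(C)C)CCC(O[Si](C)(C)C)=CC1OC | intermediate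
7 | rac-4-{[(tert-butyldimethylsilyl)oxy]methyl}-4-vinylcyclohex-2-en-1-one | C=CC1(CO[Si](C)(C)C(C)(C)C)CCC(=O)C=C1 | intermediate
8 | 4-{[(tert-butyldimethylsilyl)oxy]methyl}-4-vinylcyclohexa-2,5-dien-1-one (achiral) | C=CC1(CO[Si](C)(C)C(C)(C)C)C=CC(=O)C=C1 | intermediate
9 | 4-(hydroxymethyl)-4-vinylcyclohexa-2,5-dien-1-one (achiral) | C=CC1(CO)C=CC(=O)C=C1 | intermediate
10 | acrolein | C=CC=O | starting material
11 | 3-[(4-oxo-1-vinylcyclohexa-2,5-dien-1-yl)methoxy]propanal | C=CC1(COCCC=O)C=CC(=O)C=C1 | intermediate
12 | (5αH)-3,14-epoxy-7-oxo-11,12,13-trinorelema-1,8-dien-15-al (cis-fused; C4 epimers) | C=C[C@@]12COCC(C=O)[C@@H]1CC(=O)C=C2 | intermediate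
13 | (5αH)-3,14-epoxy-15,15-dimethoxy-11,12,13-trinorelema-1,8-dien-7-one | C=C[C@@]12COCC(C(OC)OC)[C@@H]1CC(=O)C=C2 | intermediate
14 | (5αH)-3,14-epoxy-15,15-dimethoxy-7-(triethylsilyloxy)-11,12,13-trinorelema-1,7-diene | C=C[C@@]12COCC(C(OC)OC)[C@@H]1CC(O[Si](CC)(CC)CC)=CC2 | intermediate
15 | (5αH)-3,14-epoxy-15,15-dimethoxy-8α-(triethylsilyloxy)-11,12,13-trinorelem-1-en-7-one | C=C[C@@]12COCC(C(OC)OC)[C@@H]1CC(=O)[C@@H](O[Si](CC)(CC)CC)C2 | intermediate
16 | (5αH)-3,14-epoxy-15,15-dimethoxy-8α-(triethylsilyloxy)-7-(trimethylsilyloxy)-11,12,13-trinorelema-1,6-diene | C=C[C@@]12COCC(C(OC)OC)[C@@H]1C=C(O[Si](C)(C)C)[C@@H](O[Si](CC)(CC)CC)C2 | intermediate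
17 | (5αH)-3,14-epoxy-15,15-dimethoxy-8α-(triethylsilyloxy)-6α-(trimethylsilyloxy)-11,12,13-trinorelem-1-en-7-one | C=C[C@@]12COCC(C(OC)OC)[C@@H]1[C@@H](O[Si](C)(C)C)C(=O)[C@@H](O[Si](CC)(CC)CC)C2 | intermediate
18 | (5αH)-3,14-epoxy-6α-hydroxy-15,15-dimethoxy-8α-(triethylsilyloxy)-11,12,13-trinorelem-1-en-7-one | C=C[C@@]12COCC(C(OC)OC)[C@@H]1[C@@H](O)C(=O)[C@@H](O[Si](CC)(CC)CC)C2 | intermediate
19 | (triphenylphosphoranylidene)ketene | O=C=C=P(c1ccccc1)(c1ccccc1)c1ccccc1 | starting material
20 | 6α-O-[(triphenylphosphoranylidene)acetyl] ester of 18 | C=C[C@@]12COCC(C(OC)OC)[C@@H]1[C@@H](OC(=O)C=P(c3ccccc3)(c3ccccc3)c3ccccc3)C(=O)[C@@H](O[Si](CC)(CC)CC)C2 | intermediate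
21 | (5αH)-3,14-epoxy-15,15-dimethoxy-8α-(triethylsilyloxy)-13-norelema-1,7(11)-dien-12,6α-olide | C=C[C@@]12COCC(C(OC)OC)[C@@H]1[C@H]3OC(=O)C=C3[C@@H](O[Si](CC)(CC)CC)C2 | intermediate
22 | (5αH,7αH)-3,14-epoxy-15,15-dimethoxy-8α-(triethylsilyloxy)-13-norelem-1-en-12,6α-olide | C=C[C@@]12COCC(C(OC)OC)[C@@H]1[C@H]3OC(=O)C[C@@H]3[C@@H](O[Si](CC)(CC)CC)C2 | intermediate
23 | (5αH,7αH)-13-(dimethylamino)-3,14-epoxy-15,15-dimethoxy-8α-(triethylsilyloxy)elem-1-en-12,6α-olide (C11 epimers) | C=C[C@@]12COCC(C(OC)OC)[C@@H]1[C@H]3OC(=O)C(CN(C)C)[C@@H]3[C@@H](O[Si](CC)(CC)CC)C2 | intermediate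
24 | N-methyl iodide of 23 | C=C[C@@]12COCC(C(OC)OC)[C@@H]1[C@H]3OC(=O)C(C[N+](C)(C)C)[C@@H]3[C@@H](O[Si](CC)(CC)CC)C2.[I-] | intermediate
25 | (5αH,7αH)-3,14-epoxy-15,15-dimethoxy-8α-(triethylsilyloxy)elema-1,11(13)-dien-12,6α-olide | C=C[C@@]12COCC(C(OC)OC)[C@@H]1[C@H]3OC(=O)C(=C)[C@@H]3[C@@H](O[Si](CC)(CC)CC)C2 | intermediate
26 | (5αH,7αH)-3,14-epoxy-8α-hydroxy-15-oxoelema-1,11(13)-dien-12,6α-olide | C=C[C@@]12COCC(C=O)[C@@H]1[C@H]3OC(=O)C(=C)[C@@H]3[C@@H](O)C2 | intermediate
27 | ethyl 2-(hydroxymethyl)acrylate | C=C(CO)C(=O)OCC | starting material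
28 | ethyl 2-{[(tert-butyldiphenylsilyl)oxy]methyl}acrylate | C=C(CO[Si](c1ccccc1)(c1ccccc1)C(C)(C)C)C(=O)OCC | intermediate
29 | 2-{[(tert-butyldiphenylsilyl)oxy]methyl}acrylic acid | C=C(CO[Si](c1ccccc1)(c1ccccc1)C(C)(C)C)C(=O)O | intermediate
30 | 2-{[(tert-butyldiphenylsilyl)oxy]methyl}acrylic 2,4,6-trichlorobenzoic anhydride | C=C(CO[Si](c1ccccc1)(c1ccccc1)C(C)(C)C)C(=O)OC(=O)c1c(Cl)cc(Cl)cc1Cl | intermediate
31 | (5αH,7αH)-8α-{2-[(tert-butyldiphenylsilyloxy)methyl]acryloyloxy}-3,14-epoxy-15-oxoelema-1,11(13)-dien-12,6α-olide | C=C[C@@]12COCC(C=O)[C@@H]1[C@H]3OC(=O)C(=C)[C@@H]3[C@@H](OC(=O)C(=C)CO[Si](c4ccccc4)(c4ccccc4)C(C)(C)C)C2 | intermediate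
32 | 15-(trimethylsilyl) enol ether of 31 (C4=C15) | C=C[C@@]12COCC(=CO[Si](C)(C)C)[C@@H]1[C@H]3OC(=O)C(=C)[C@@H]3[C@@H](OC(=O)C(=C)CO[Si](c4ccccc4)(c4ccccc4)C(C)(C)C)C2 | intermediate
33 | (5αH,7αH)-8α-{2-[(tert-butyldiphenylsilyloxy)methyl]acryloyloxy}-15-oxo-14-(trimethylsilyloxy)elema-1,3,11(13)-trien-12,6α-olide | C=C[C@]1(CO[Si](C)(C)C)C[C@H](OC(=O)C(=C)CO[Si](c3ccccc3)(c3ccccc3)C(C)(C)C)[C@H]2C(=C)C(=O)O[C@@H]2[C@H]1C(=C)C=O | intermediate
34 | (5αH,7αH)-8α-{2-[(tert-butyldiphenylsilyloxy)methyl]acryloyloxy}-14-hydroxy-15-oxoelema-1,3,11(13)-trien-12,6α-olide | C=C[C@]1(CO)C[C@H](OC(=O)C(=C)CO[Si](c3ccccc3)(c3ccccc3)C(C)(C)C)[C@H]2C(=C)C(=O)O[C@@H]2[C@H]1C(=C)C=O | intermediate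
35 | (5αH,7αH)-14-acetoxy-8α-{2-[(tert-butyldiphenylsilyloxy)methyl]acryloyloxy}-15-oxoelema-1,3,11(13)-trien-12,6α-olide | C=C[C@]1(COC(C)=O)C[C@H](OC(=O)C(=C)CO[Si](c3ccccc3)(c3ccccc3)C(C)(C)C)[C@H]2C(=C)C(=O)O[C@@H]2[C@H]1C(=C)C=O | intermediate
36 | (5αH,7αH)-14-acetoxy-8α-[2-(hydroxymethyl)acryloyloxy]-15-oxoelema-1,3,11(13)-trien-12,6α-olide (CNP0185525.1) | C=C[C@]1(COC(C)=O)C[C@H](OC(=O)C(=C)CO)[C@H]2C(=C)C(=O)O[C@@H]2[C@H]1C(=C)C=O | target

## Step count and least certain steps

Total: 18 steps. Longest linear sequence: 16 steps (1–12 and 15–18); steps 13–14 are a two-step side branch.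

**Step 6 (key step).** The reversible oxa-Michael addition may lag behind oligomerisation of acrolein. The amine may trigger loss of formaldehyde from 9 with aromatisation. Group selection between the two enone halves may be poor, because the enamine exists only after an intermolecular step. Fallback: the two bond formations are separated. Setting out from 9, a trimethylphosphine-catalysed hydroalkoxylation of 10 gives the alkoxy aldehyde 11, which is isolated. 11 is then cyclised in a purely intramolecular enamine Michael reaction with a chiral secondary amine optimised for that step alone (the exact substrate type of the closest precedent). Acetalisation of 12 as before returns to the route at 13. No compound outside the list is made (F0).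

**Step 16.** The closed silyl enol ether may persist without ionisation of the C3–O14 bond, or the silyl ether may add back to the activated enal, because the closed constitution is the more stable one. Fallback by oxygen-to-sulfur exchange, setting out from 31:
- Thiophenol with catalytic Et3N opens the ring. The alkoxide released by E1cB is protonated by the thiol and the enal is captured by thia-Michael addition, which is far more favourable than the oxa-Michael. The two α-methylene units also take up thiophenol and are thereby protected. The product is the hydroxy tris-sulfide F1.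
- Acetylation (Ac2O, pyridine) gives the acetate F2.
- Oxidation (NaIO4 or mCPBA at −78 °C) gives the tris-sulfoxide F3. Thermal syn-elimination (toluene, 90–110 °C) regenerates all three methylene groups and returns to the route at 35.

**Step 10.** Hydride may be delivered to the β-face of C7 (equatorial attack by a bulky copper hydride), which would give the cis-fused lactone; C7 cannot be corrected later. Fallback by hydroxyl-directed hydrogenation with the vinyl group masked, setting out from 21:
- HF·pyridine gives the 8α-hydroxy butenolide F4.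
- Pyridinium tribromide adds bromine to the electron-rich vinyl group only, giving the dibromide F5.
- [Ir(cod)(PCy3)(py)]PF6/H2 delivers hydrogen to C7 from the face of the 8α-hydroxyl, giving the trans-lactone dibromide F6.
- Zinc (EtOH, NH4Cl) restores the vinyl group in the hydroxy lactone F7.
- TESCl/imidazole returns to the route at 22.

**Step 8.** Enolisation may occur towards C8 (silyloxy-bearing) instead of C6, or the silyl group may migrate between O8 and O6 under base. Fallback that fixes C6 before C8, setting out from 13: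
- Mn(OAc)3 in hot benzene acetoxylates the only enolisable position of the enone (C6), giving the 6α-acetoxy enone F8.
- Hydrosilylation/Rubottom oxidation as in step 7 gives the 6α-acetoxy-8α-silyloxy ketone F9.
- Mild methanolysis (K2CO3, MeOH, −20 °C) returns to the route at 18.

## Further compounds

F0 | step 6 | none | none
F1 | step 16 | (5αH,7αH)-14-hydroxy-15-oxo-3,13-bis(phenylthio)-8α-{3-[(tert-butyldiphenylsilyl)oxy]-2-[(phenylthio)methyl]propanoyloxy}elem-1-en-12,6α-olide (epimers at C4, C11 and the side-chain α-carbon) | C=C[C@]1(CO)C[C@H](OC(=O)C(CSc3ccccc3)CO[Si](c3ccccc3)(c3ccccc3)C(C)(C)C)[C@H]2C(CSc3ccccc3)C(=O)O[C@@H]2[C@H]1C(CSc4ccccc4)C=O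
F2 | step 16 | 14-acetate of F1 | C=C[C@]1(COC(C)=O)C[C@H](OC(=O)C(CSc3ccccc3)CO[Si](c3ccccc3)(c3ccccc3)C(C)(C)C)[C@H]2C(CSc3ccccc3)C(=O)O[C@@H]2[C@H]1C(CSc4ccccc4)C=O
F3 | step 16 | tris-sulfoxide of F2 | C=C[C@]1(COC(C)=O)C[C@H](OC(=O)C(CS(=O)c3ccccc3)CO[Si](c3ccccc3)(c3ccccc3)C(C)(C)C)[C@H]2C(CS(=O)c3ccccc3)C(=O)O[C@@H]2[C@H]1C(CS(=O)c4ccccc4)C=O
F4 | step 10 | (5αH)-3,14-epoxy-8α-hydroxy-15,15-dimethoxy-13-norelema-1,7(11)-dien-12,6α-olide | C=C[C@@]12COCC(C(OC)OC)[C@@H]1[C@H]3OC(=O)C=C3[C@@H](O)C2
F5 | step 10 | (5αH)-1,2-dibromo-3,14-epoxy-8α-hydroxy-15,15-dimethoxy-13-norelem-7(11)-en-12,6α-olide (C1 epimers) | BrCC(Br)[C@@]12COCC(C(OC)OC)[C@@H]1[C@H]3OC(=O)C=C3[C@@H](O)C2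
F6 | step 10 | (5αH,7αH)-1,2-dibromo-3,14-epoxy-8α-hydroxy-15,15-dimethoxy-13-norelemano-12,6α-olide (C1 epimers) | BrCC(Br)[C@@]12COCC(C(OC)OC)[C@@H]1[C@H]3OC(=O)C[C@@H]3[C@@H](O)C2
F7 | step 10 | (5αH,7αH)-3,14-epoxy-8α-hydroxy-15,15-dimethoxy-13-norelem-1-en-12,6α-olide | C=C[C@@]12COCC(C(OC)OC)[C@@H]1[C@H]3OC(=O)C[C@@H]3[C@@H](O)C2
F8 | step 8 | (5αH)-6α-acetoxy-3,14-epoxy-15,15-dimethoxy-11,12,13-trinorelema-1,8-dien-7-one | C=C[C@@]12COCC(C(OC)OC)[C@@H]1[C@@H](OC(C)=O)C(=O)C=C2
F9 | step 8 | (5αH)-6α-acetoxy-3,14-epoxy-15,15-dimethoxy-8α-(triethylsilyloxy)-11,12,13-trinorelem-1-en-7-one | C=C[C@@]12COCC(C(OC)OC)[C@@H]1[C@@H](OC(C)=O)C(=O)[C@@H](O[Si](CC)(CC)CC)C2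
A1 | alternative 1 | 6-(prop-1-en-2-yl)-2-oxaspiro[4.5]dec-7-en-1-one (lactone carbonyl cis to the propenyl group; C5/C10 as in the target) | C=C(C)[C@@H]1C=CCC[C@@]12CCOC2=O
A2 | alternative 2 | 14-acetoxy-8α-[2-(hydroxymethyl)acryloyloxy]-15-oxogermacra-1(10),4,11(13)-trien-12,6α-olide (both ring alkenes ring-trans) | CC(=O)OC/C1=C\CC/C(C=O)=C/[C@H]2OC(=O)C(=C)[C@@H]2[C@@H](OC(=O)C(=C)CO)C1
A3 | alternative 3 | methyl (2Z)-2-(bromomethyl)-4-[(tert-butyldimethylsilyl)oxy]-7-formyl-6-{[(4-methoxybenzyl)oxy]methyl}-8-methyl-6-vinylnona-2,8-dienoate (C8, C10 and C5 of the target as chain C4, C6 and C7) | COC(=O)/C(CBr)=C/[C@@H](O[Si](C)(C)C(C)(C)C)C[C@](C=C)(COCc1ccc(OC)cc1)[C@@H](C=O)C(C)=C
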